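(Readings and results were computed on assumed constants.)

Start from a leftover. In the north-west flask, the first nucleophile left at the end should be its charge, less the protic impurity (which we count as quenching an equal amount), less what became target.

the same everywhere: substrate 0.20 mM
- north-west: first nucleophile 0.22 mM; second nucleophile 1 mM; protic impurity 0.060 mM; the very flask that is asked about, followed so far
- east: first nucleophile 0.22 mM; second nucleophile 0.50 mM; protic impurity 0.060 mM; run made earlier
- flask: first nucleophile 0.220 mM; second nucleophile 1.00 mM; protic impurity 0.0600 mM; time 12 min

- north-west (time / min: target / %, other capture product / %, substrate / %): 0.333: 21.1, 45.4, 32.3; 1.00: 31.7, 64.8, 4.4; 1.50: 32.9, 66.6, 0.1; 2.50: 33.3, 66.6, 0.1; 4.00: 33.5, 66.8, 0; 5.00: 32.9, 66.7, 0.8; 6.00: 32.8, 67.5, 0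
- east (time / min: target / %, other capture product / %, substrate / %): 0.667: 41.7, 47.5, 11.0; 2.00: 46.6, 53.1, 0.8; 3.00: 47.2, 52.5, 0; 5.00: 46.7, 52.9, 0; 8.00: 46.3, 52.8, 0; 10.0: 47.1, 51.8, 0; 12.0: 46.1, 52.3, 0

(each reading ± 0.5 percentage points)

1. ratio of target to other capture product at 0.30 s
2. ratio of target to other capture product at 15 s
3. ratio of target to other capture product at 12 min
4. which of target and other capture product there is more of at 12 min

- what may be going on: substrate -> intermediate; first nucleophile + intermediate -> target; second nucleophile + intermediate -> other capture product; first nucleophile + protic impurity -> quenched reagent; second nucleophile -> decomposed reagent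

The last 4 readings of the north-west run give a ratio of target to other capture product of 0.495. Target is then 33.1% of the substrate, and the leftover is 0.0938 mM. The east flask differs by one charge, with half the second nucleophile. It reads 0.888, so target is 47.0% and the leftover is 0.0660 mM.

Both captures compete for one intermediate, so the ratio should follow c(first nucleophile)/c(second nucleophile). Yet the east ratio is up by a factor of 1.79, and the mean active first nucleophile, halfway between the charge less impurity and the leftover, is lower in the east flask, 0.113 mM against 0.127 mM. We therefore define the capture number, an effective selectivity factor, as the end ratio times the charge of second nucleophile over that mean. It reads 3.90 in the north-west flask and 3.93 in the east flask.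

The asked flask has the north-west charge, and its substrate already reads 0% at 6.00 min, so we commit to 0.495 at 12 min.

The forecast gives 0.52 at 0.30 s, 0.46 at 15 s and 0.497 at 12 min, with other capture product ahead; for the value at 12 min and the lead, its ground is that “the ratio is simply its plateau”.

The flask gives 0.540, 0.455 and 0.488, with other capture product at 67.2% against target at 32.8%.

    substrate → intermediate (k = 0.0549 /s)
    first nucleophile + intermediate → target (k = 44200 /M/s)
    second nucleophile + intermediate → other capture product (k = 17800 /M/s)
    first nucleophile + protic impurity → quenched reagent (k = 1400 /M/s)
    second nucleophile → decomposed reagent (k = 0.0154 /s)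

At 0.699 min the second nucleophile takes the intermediate 1.7 times as fast as the first nucleophile does. By 1.20 min that capture has 99% of its turnover behind it, with 1.92% of the substrate remaining. The flask's first nucleophile ends at 42.9% of its charge, against our leftover of 42.6%, and its capture number comes to 3.83. In the neighbour charged with 0.40 mM of second nucleophile, first nucleophile ends at 25.6%, the north-west capture number then gives 1.06, and that flask stands at 1.08.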